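Decalin carbons carry drimane numbers throughout: C1–C3 methylenes, C4 gem-dimethyl, C5=C6 olefin, C7 methylene, C8 (methyl), C9 (methyl and C11), C10 (hydrogen). C11 is the carbon between C9 and the oxygenated six-membered ring. Compound numbers 1–21 are those of the steps and of the compound list.

## Analysis of the target

Compound 21 is a sesquiterpenoid hydroxyquinone: a 2-hydroxy-5-methoxy-1,4-benzoquinone whose C3 is joined through the C11 methylene to C9 of a 4,4,8,9-tetramethyl octalin (rings A and B) with a trisubstituted C5=C6 olefin. The three stereocenters are contiguous: C8 (S), the quaternary C9 (R) and C10 (S). The methyl groups on C8 and C9 are cis, and C11 and H10 lie on the other face, so in a ring B chair the C8 methyl group, C11 and the C10–C1 bond are equatorial and the C9 methyl group is axial. The quinone is a vinylogous acid and ester that tolerates neither organometallic reagents nor hydrides, so it has to appear last. The C5=C6 olefin sits next to the quaternary C4: protonation gives a tertiary C5 cation that can lose a proton toward C10 or take a methyl group from C4, so strong acid is excluded once the olefin exists. C11 is neopentyl and shielded by C9 and by two ortho oxygens, which rules out displacement at C11 and makes a C11 cation prone to a 1,2-shift from C9. The difficulty is a quaternary carbon between two tertiary stereocenters in a carbocycle without heteroatom handles, as a single enantiomer, with the olefin in one defined position. The strategy rests on one feature: C9 is alpha to C11 and bonded to both C8 and C10, and C8 and C10 are each beta to C6. With carbonyl groups at C11 and C6, C9 is the nucleophilic carbon of an aryl ethyl ketone and C8 and C10 are the two beta carbons of a cross-conjugated dienone.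

## Retrosynthetic reasoning

**21 to 19 (via 20).** The hydroxyquinone is taken back to the dimethoxyquinone 20 and this to the tetramethoxyarene 19. The arene survives every C–C bond formation and reduction of the route. It is symmetric about the C11–aryl axis, so either para pair of methoxy groups gives the same quinone on oxidative demethylation. The forward steps have to oxidise the ring without touching the olefin and then hydrolyse only the methoxy group next to the side chain.

**19 to 16 (via 18 and 17).** The two C11–H bonds are traced to the C11 carbonyl of ketone 16. The carbonyl is what makes C9 nucleophilic in the key step, so it must be carried to this point and then removed. Removal goes through alcohol 17 and xanthate 18 by a radical chain. A C11 radical does not rearrange, whereas an ionic reduction would pass through a C11 cation next to the quaternary C9 and would need acid in the presence of the olefin.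

**16 to 14 (via 15).** The C5=C6 olefin is traced to the C6 carbonyl of diketone 14 through the axial alcohol 15. The two carbonyl groups of 14 differ greatly in accessibility, so the C6 ketone alone can be reduced. An axial C6 leaving group is anti to the axial H5, and elimination toward the tertiary position gives the trisubstituted olefin. Placing this before the C11 reduction keeps the two oxygen functions apart without protecting groups.

**14 to 7 and 12 (via 13).** Both ring bonds to C9 are cut, C8–C9 and C9–C10. This is the only disconnection that removes the quaternary carbon and all three stereocenters at once. It leaves two fragments of similar size, dienone 7 and aryl ethyl ketone 12, each with its polarity already in place. Forward, the enolate of 12 must add first to the crotonyl terminus of 7 under control of a chiral cation (C8), giving the open-chain diketone 13. The C9 enolate of 13 must then close ring B on C10 through a chair that sets C9 and C10 relative to C8. Cutting elsewhere, for instance at C5–C10 or C7–C8, would keep the quaternary centre inside one fragment and leave it to be made separately.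

**7 to 1, 2 and 4 (via 6, 5 and 3).** The bond between the ring and the carbonyl carbon is cut. The vinyllithium 5 comes regiospecifically from hydrazone 3, because ketone 1 has only one enolisable side, and it adds to aldehyde 4. The resulting doubly allylic alcohol 6 is oxidised to 7. The gem-dimethyl group is bought with 1.

**12 to 8 and 9 (via 11 and 10).** The aryl–carbonyl bond is cut. Arene 8 is lithiated between two methoxy groups to give 10, which adds to aldehyde 9. Alcohol 11 is oxidised to 12. Symmetry of 8 removes any regiochemical question.

## Alternatives that were turned down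

**Alternative 1:** The two C4–CH3 bonds are disconnected. The ring system is made first as the conjugated 4-en-3-one A2, which already carries C8, C9, C10 and the arylmethyl group. Excess tert-butoxide and methyl iodide then convert A2 through its extended dienolate into the 4,4-dimethyl-5-en-3-one A1, with the olefin moving out of conjugation to C5=C6.
- For it: the reaction is a classic of terpenoid synthesis, installs the gem-dimethyl group and the olefin in one flask, and carries C11 at the methylene level throughout, so no C11 deoxygenation is needed. On these points it is stronger than the chosen route.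
- Against it: A2 has a hydrogen on C10, which is a second gamma position. Deprotonation there gives the more substituted dienolate, scrambles C10 and leads toward a C5=C10 olefin; the reliable precedents have C10 blocked by a methyl group. The C3 ketone of A1, flanked by the new quaternary centre, must then be removed under forcing conditions. The real problem, the C8–C9–C10 triad with its quaternary centre, is only moved back into the synthesis of A2.
- Comparison: the chosen route makes that triad and ring B in one step from two small fragments, and takes the gem-dimethyl group from a commercial ketone.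

**Alternative 2:** The C7–C8 and C9–C10 bonds are disconnected. Diene A4 and tiglic aldehyde A5 combine in a Diels–Alder reaction under a chiral Lewis acid, with the formyl group exo, to give aldehyde A3.
- For it: this is the shortest route. One step closes ring B, sets all three stereocenters from the E geometry of A5 and the exo mode, and delivers the C5=C6 olefin directly, so the dehydration question of the chosen route does not arise. On step economy and olefin placement it is stronger.
- Against it: A5 is a beta-substituted, alpha-branched enal of low reactivity. The two alkyl groups of A4 direct the regiochemistry in opposite senses. Enantioselective exo additions of such enals are well founded for cyclopentadiene and simple dienes but not for a hindered, acid-sensitive semicyclic diene. The aryl group must then be added to the neopentyl aldehyde A3 and the resulting alcohol deoxygenated.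
- Comparison: the chosen route fixes regiochemistry through the polarity of 7 and 12 alone. Only one stereocenter has to be induced by a catalyst, the other two following from an intramolecular chair, and the arene is attached before the congested centre is made.

**Alternative 3:** The C9–C10 bond is disconnected. The acyclic beta-keto ester A7, an 8-phenylmenthyl ester of the hand appropriate for A6, is oxidised by Mn(OAc)3 to the C9 radical, which adds 6-endo to the cyclohexene. Cu(OAc)2 oxidises the tertiary C5 radical to the C5=C6 olefin, giving keto ester A6.
- For it: radical additions are less sensitive to steric crowding than enolate additions, so the C9–C10 bond may form more readily than in the chosen route. The olefin is placed by the termination step, and auxiliary control of such cyclisations is established.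
- Against it: A6 has neither methyl group in its final form. The C8 ketone must become a methyl-bearing stereocenter late and without a strong bias. The C9 ester must be reduced to a methyl group at a neopentyl position. The auxiliary is stoichiometric. The electron-rich tetramethoxybenzyl group is exposed to a one-electron oxidant.
- Comparison: the chosen route brings both methyl groups in as methyl groups and needs only functional group removal after the ring is closed.

Key step: step 6

Assumption: the sense of induction of the ammonium salt with dienone 7 cannot be assigned in advance; the route is written for the pseudoenantiomer, cinchonine- or cinchonidine-derived, that gives 13 with the S configuration at C8.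

## Route

Step 1
Reactants: 1 2,2-dimethylcyclohexanone; 2 2,4,6-tri(propan-2-yl)benzenesulfonohydrazide
Product: 3 (E)-N'-(2,2-dimethylcyclohexylidene)-2,4,6-tri(propan-2-yl)benzenesulfonohydrazide
Conditions: MeOH, HCl (cat.), rt
Reagents that add atoms: none
Why: Acid-catalysed condensation of a ketone with an arenesulfonyl hydrazide; the N–N bond settles anti to the quaternary carbon, that is syn to the only alpha methylene group, which is the geometry the next step needs.

Step 2
Reactants: 3 (E)-N'-(2,2-dimethylcyclohexylidene)-2,4,6-tri(propan-2-yl)benzenesulfonohydrazide; 4 (E)-but-2-enal (crotonaldehyde)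
Product: 6 (E)-1-(6,6-dimethylcyclohex-1-en-1-yl)but-2-en-1-ol (racemic), via 6,6-dimethylcyclohex-1-enyllithium 5 (not isolated)
Conditions: n-BuLi (2.1 equiv), TMEDA, hexane/THF, −78 → 0 °C; then 4, −78 °C; H2O
Reagents that add atoms: none
Why: Shapiro reaction: deprotonation at N–H and at the syn alpha methylene, then loss of sulfinate and N2, gives the vinyllithium regiospecifically because the other alpha position is quaternary; at −78 °C it adds 1,2 to the aldehyde. The carbinol stereocenter is not controlled and is removed in step 3.

Step 3
Reactants: 6 (E)-1-(6,6-dimethylcyclohex-1-en-1-yl)but-2-en-1-ol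
Product: 7 (E)-1-(6,6-dimethylcyclohex-1-en-1-yl)but-2-en-1-one
Conditions: MnO2 (activated, excess), CH2Cl2, rt
Reagents that add atoms: none
Why: Oxidation of a doubly allylic alcohol with MnO2 under neutral conditions, which leaves both olefins and the E geometry untouched.

Step 4
Reactants: 8 1,2,4,5-tetramethoxybenzene; 9 propanal
Product: 11 1-(2,3,5,6-tetramethoxyphenyl)propan-1-ol (racemic), via 2,3,5,6-tetramethoxyphenyllithium 10 (not isolated)
Conditions: n-BuLi, THF, 0 °C; then 9, −78 °C → rt; H2O
Reagents that add atoms: none
Why: Directed ortho-metalation at the C–H flanked by two methoxy groups, the two such positions of 8 being equivalent, followed by addition of the aryllithium to the aldehyde.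

Step 5
Reactants: 11 1-(2,3,5,6-tetramethoxyphenyl)propan-1-ol
Product: 12 1-(2,3,5,6-tetramethoxyphenyl)propan-1-one
Conditions: Dess–Martin periodinane (1,1,1-triacetoxy-1,1-dihydro-1,2-benziodoxol-3(1H)-one), CH2Cl2, rt
Reagents that add atoms: none
Why: Dess–Martin oxidation of a secondary benzylic alcohol; the neutral two-electron oxidant does not demethylate the electron-rich ring.

Step 6
Reactants: 7 (E)-1-(6,6-dimethylcyclohex-1-en-1-yl)but-2-en-1-one; 12 1-(2,3,5,6-tetramethoxyphenyl)propan-1-one
Product: 14 (3S,4R,4aR,8aS)-3,4,8,8-tetramethyl-4-(2,3,5,6-tetramethoxybenzoyl)octahydronaphthalen-1(2H)-one, via open-chain Michael adduct 13 (not isolated)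
Conditions: O-allyl-N-(9-anthracenylmethyl)cinchoninium or -cinchonidinium bromide (10 mol%, pseudoenantiomer chosen for (3S)-13), CsOH·H2O (20 mol%), toluene, −40 °C; then KOtBu (30 mol%), t-BuOH/THF, −40 → 0 °C; aq NH4Cl
Reagents that add atoms: none
Why: Double Michael (formal [5+1]) annulation run as two stages in one flask; the closest known reaction types are the cinchona ammonium salt-catalysed Michael addition of aryl ketone enolates to enones and the base-mediated double conjugate addition of ketone or active-methylene pronucleophiles to divinyl ketones. In stage one the enolate of 12, held as an ion pair with the chiral ammonium cation, adds to the crotonyl beta carbon of 7 (C8), forming C8–C9 and giving 13; the choice between the two beta carbons comes from the substrate, because the ring enone has a fully substituted alpha carbon next to the gem-dimethyl group and is twisted out of conjugation. C8 is set here by the face of the enone that the ion pair exposes; C9 in 13 is an epimer mixture, which does not matter because it is deprotonated next. In stage two KOtBu/t-BuOH interconverts the enolates of 13, and the tertiary C9 enolate closes ring B by 6-endo-trig conjugate addition to C10, forming C9–C10 and the C5=C6 enolate. The closure goes through a chair in which the C8 methyl group is equatorial and C8–H lies in the plane of the exocyclic C9=C11 enolate (least A(1,3) strain), so C10 bonds to the face of C9 that leaves the aroyl group equatorial and the C9 methyl group axial and cis to the C8 methyl group. C10 follows from the same chair: C1 is trans to C6 across C5=C10 and must become equatorial, which places H10 axial and anti to the C9 methyl group. C5 is protonated under equilibrating conditions and should settle as the trans ring fusion; it is erased in step 8 in any case. The step needs the first addition not to reverse, so the closure is run at 0 °C or below and its diastereoselectivity is taken from the kinetic chair, not from equilibration.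

Step 7
Reactants: 14 (3S,4R,4aR,8aS)-3,4,8,8-tetramethyl-4-(2,3,5,6-tetramethoxybenzoyl)octahydronaphthalen-1(2H)-one
Product: 15 [(1R,2S,4S,4aS,8aR)-4-hydroxy-1,2,5,5-tetramethyldecahydronaphthalen-1-yl](2,3,5,6-tetramethoxyphenyl)methanone
Conditions: LiBH(s-Bu)3, THF, −78 → 0 °C; then NaOH, H2O2
Reagents that add atoms: none
Why: Reduction of a cyclohexanone by a bulky trialkylborohydride, which attacks along the equatorial direction away from the axial C4 methyl group and should give the axial C6 alcohol (OH anti to H5). The C11 ketone, buried between the quaternary C9 and the di-ortho-substituted ring, should not be reduced.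

Step 8
Reactants: 15 [(1R,2S,4S,4aS,8aR)-4-hydroxy-1,2,5,5-tetramethyldecahydronaphthalen-1-yl](2,3,5,6-tetramethoxyphenyl)methanone
Product: 16 [(1R,2S,8aR)-1,2,5,5-tetramethyl-1,2,3,5,6,7,8,8a-octahydronaphthalen-1-yl](2,3,5,6-tetramethoxyphenyl)methanone
Conditions: POCl3, pyridine, 0 → 60 °C
Reagents that add atoms: none
Why: Dehydration by E2 elimination of the dichlorophosphate: the axial leaving group is anti-periplanar to the axial H5, and loss of the tertiary proton gives the more substituted C5=C6 olefin (Zaitsev), as is general for axial cyclohexanols with an anti tertiary hydrogen. The C11 ketone cannot enolise and is inert, and no free cation is formed that could shift a C4 methyl group.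

Step 9
Reactants: 16 [(1R,2S,8aR)-1,2,5,5-tetramethyl-1,2,3,5,6,7,8,8a-octahydronaphthalen-1-yl](2,3,5,6-tetramethoxyphenyl)methanone
Product: 17 [(1R,2S,8aR)-1,2,5,5-tetramethyl-1,2,3,5,6,7,8,8a-octahydronaphthalen-1-yl](2,3,5,6-tetramethoxyphenyl)methanol (C11 epimers)
Conditions: LiAlH4, THF, reflux
Reagents that add atoms: none
Why: LiAlH4 reduction of the hindered, non-enolisable aryl ketone at reflux; the new C11 stereocenter is not controlled because it is removed in step 11.

Step 10
Reactants: 17 [(1R,2S,8aR)-1,2,5,5-tetramethyl-1,2,3,5,6,7,8,8a-octahydronaphthalen-1-yl](2,3,5,6-tetramethoxyphenyl)methanol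
Product: 18 O-{[(1R,2S,8aR)-1,2,5,5-tetramethyl-1,2,3,5,6,7,8,8a-octahydronaphthalen-1-yl](2,3,5,6-tetramethoxyphenyl)methyl} S-methyl carbonodithioate
Conditions: KH, THF, 0 °C; CS2; then MeI, rt
Reagents that add atoms: carbon disulfide, S=C=S; iodomethane, CI
Why: Xanthate formation, the first half of a Barton–McCombie deoxygenation: the potassium alkoxide adds to the small electrophile CS2 even at a neopentyl carbinol, and the dithiocarbonate salt is S-methylated.

Step 11
Reactants: 18 O-{[(1R,2S,8aR)-1,2,5,5-tetramethyl-1,2,3,5,6,7,8,8a-octahydronaphthalen-1-yl](2,3,5,6-tetramethoxyphenyl)methyl} S-methyl carbonodithioate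
Product: 19 1,2,4,5-tetramethoxy-3-{[(1R,2S,8aS)-1,2,5,5-tetramethyl-1,2,3,5,6,7,8,8a-octahydronaphthalen-1-yl]methyl}benzene
Conditions: Bu3SnH, azobisisobutyronitrile (cat.), toluene, 110 °C
Reagents that add atoms: none
Why: Barton–McCombie deoxygenation: the stannyl radical adds to the thiocarbonyl group, the C11–O bond fragments to a benzylic radical, and this takes hydrogen from Bu3SnH. A neopentyl radical does not undergo 1,2-alkyl shifts, so C9 and the olefin stay as they are.

Step 12
Reactants: 19 1,2,4,5-tetramethoxy-3-{[(1R,2S,8aS)-1,2,5,5-tetramethyl-1,2,3,5,6,7,8,8a-octahydronaphthalen-1-yl]methyl}benzene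
Product: 20 2,5-dimethoxy-3-{[(1R,2S,8aS)-1,2,5,5-tetramethyl-1,2,3,5,6,7,8,8a-octahydronaphthalen-1-yl]methyl}cyclohexa-2,5-diene-1,4-dione
Conditions: (NH4)2Ce(NO3)6, MeCN/H2O, 0 °C
Reagents that add atoms: water, O
Why: Oxidative demethylation of a para-dimethoxyarene by tetravalent cerium (electron transfer, attack of water, loss of methanol); by the symmetry of the ring either para pair gives the same quinone, and the arene should be oxidised far faster than the isolated olefin.

Step 13
Reactants: 20 2,5-dimethoxy-3-{[(1R,2S,8aS)-1,2,5,5-tetramethyl-1,2,3,5,6,7,8,8a-octahydronaphthalen-1-yl]methyl}cyclohexa-2,5-diene-1,4-dione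
Product: 21 2-hydroxy-5-methoxy-3-{[(1R,2S,8aS)-1,2,5,5-tetramethyl-1,2,3,5,6,7,8,8a-octahydronaphthalen-1-yl]methyl}cyclohexa-2,5-diene-1,4-dione
Conditions: KOH, MeOH/H2O, rt; then dilute HCl, 0 °C
Reagents that add atoms: potassium hydroxide, [K+].[OH-]
Why: Addition–elimination of hydroxide at a vinylogous ester: the methoxy group between the carbonyl and the neopentyl side chain is twisted out of conjugation, so its carbon is the more electrophilic one, and the hydroxyquinone anion formed is a vinylogous carboxylate that resists a second hydrolysis. Base is used so that the C5=C6 olefin is not protonated.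

## Compound list

1 | 2,2-dimethylcyclohexanone | CC1(C)CCCCC1=O | starting material
2 | 2,4,6-tri(propan-2-yl)benzenesulfonohydrazide | CC(C)c1cc(C(C)C)c(S(=O)(=O)NN)c(C(C)C)c1 | starting material
3 | (E)-N'-(2,2-dimethylcyclohexylidene)-2,4,6-tri(propan-2-yl)benzenesulfonohydrazide | CC1(C)CCCC/C1=N\NS(=O)(=O)c1c(C(C)C)cc(C(C)C)cc1C(C)C | intermediate
4 | (E)-but-2-enal (crotonaldehyde) | C/C=C/C=O | starting material
5 | (6,6-dimethylcyclohex-1-en-1-yl)lithium | [Li]C1=CCCCC1(C)C | intermediate (not isolated)
6 | (E)-1-(6,6-dimethylcyclohex-1-en-1-yl)but-2-en-1-ol (racemic) | C/C=C/C(O)C1=CCCCC1(C)C | intermediate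
7 | (E)-1-(6,6-dimethylcyclohex-1-en-1-yl)but-2-en-1-one | C/C=C/C(=O)C1=CCCCC1(C)C | intermediate
8 | 1,2,4,5-tetramethoxybenzene | COc1cc(OC)c(OC)cc1OC | starting material
9 | propanal | CCC=O | starting material
10 | (2,3,5,6-tetramethoxyphenyl)lithium | [Li]c1c(OC)c(OC)cc(OC)c1OC | intermediate (not isolated)
11 | 1-(2,3,5,6-tetramethoxyphenyl)propan-1-ol (racemic) | CCC(O)c1c(OC)c(OC)cc(OC)c1OC | intermediate
12 | 1-(2,3,5,6-tetramethoxyphenyl)propan-1-one | CCC(=O)c1c(OC)c(OC)cc(OC)c1OC | intermediate
13 | (3S)-1-(6,6-dimethylcyclohex-1-en-1-yl)-3,4-dimethyl-5-(2,3,5,6-tetramethoxyphenyl)pentane-1,5-dione (C4 epimers; chain C3 is C8, chain C4 is C9) | COc1cc(OC)c(OC)c(C(=O)C(C)[C@@H](C)CC(=O)C2=CCCCC2(C)C)c1OC | intermediate (not isolated)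
14 | (3S,4R,4aR,8aS)-3,4,8,8-tetramethyl-4-(2,3,5,6-tetramethoxybenzoyl)octahydronaphthalen-1(2H)-one | COc1cc(OC)c(OC)c(C(=O)[C@@]2(C)[C@@H]3CCCC(C)(C)[C@H]3C(=O)C[C@@H]2C)c1OC | intermediate
15 | [(1R,2S,4S,4aS,8aR)-4-hydroxy-1,2,5,5-tetramethyldecahydronaphthalen-1-yl](2,3,5,6-tetramethoxyphenyl)methanone | COc1cc(OC)c(OC)c(C(=O)[C@@]2(C)[C@@H]3CCCC(C)(C)[C@H]3[C@@H](O)C[C@@H]2C)c1OC | intermediate
16 | [(1R,2S,8aR)-1,2,5,5-tetramethyl-1,2,3,5,6,7,8,8a-octahydronaphthalen-1-yl](2,3,5,6-tetramethoxyphenyl)methanone | COc1cc(OC)c(OC)c(C(=O)[C@@]2(C)[C@@H]3CCCC(C)(C)C3=CC[C@@H]2C)c1OC | intermediate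
17 | [(1R,2S,8aR)-1,2,5,5-tetramethyl-1,2,3,5,6,7,8,8a-octahydronaphthalen-1-yl](2,3,5,6-tetramethoxyphenyl)methanol (C11 epimers) | COc1cc(OC)c(OC)c(C(O)[C@@]2(C)[C@@H]3CCCC(C)(C)C3=CC[C@@H]2C)c1OC | intermediate
18 | O-{[(1R,2S,8aR)-1,2,5,5-tetramethyl-1,2,3,5,6,7,8,8a-octahydronaphthalen-1-yl](2,3,5,6-tetramethoxyphenyl)methyl} S-methyl carbonodithioate (C11 epimers) | COc1cc(OC)c(OC)c(C(OC(=S)SC)[C@@]2(C)[C@@H]3CCCC(C)(C)C3=CC[C@@H]2C)c1OC | intermediate
19 | 1,2,4,5-tetramethoxy-3-{[(1R,2S,8aS)-1,2,5,5-tetramethyl-1,2,3,5,6,7,8,8a-octahydronaphthalen-1-yl]methyl}benzene | COc1cc(OC)c(OC)c(C[C@@]2(C)[C@@H]3CCCC(C)(C)C3=CC[C@@H]2C)c1OC | intermediate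
20 | 2,5-dimethoxy-3-{[(1R,2S,8aS)-1,2,5,5-tetramethyl-1,2,3,5,6,7,8,8a-octahydronaphthalen-1-yl]methyl}cyclohexa-2,5-diene-1,4-dione | COC1=CC(=O)C(OC)=C(C[C@@]2(C)[C@@H]3CCCC(C)(C)C3=CC[C@@H]2C)C1=O | intermediate
21 | 2-hydroxy-5-methoxy-3-{[(1R,2S,8aS)-1,2,5,5-tetramethyl-1,2,3,5,6,7,8,8a-octahydronaphthalen-1-yl]methyl}cyclohexa-2,5-diene-1,4-dione | COC1=CC(=O)C(O)=C(C[C@@]2(C)[C@@H]3CCCC(C)(C)C3=CC[C@@H]2C)C1=O | target

## Step count and least certain steps

Total step count: 13. Longest linear sequence: 11 steps (steps 1–3 and 6–13); the arene branch (steps 4 and 5) joins at step 6.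

**Step 6 (key step).** Two things are most likely to go wrong. The first is weak facial control in the first addition: the acceptor has only a methyl group at its beta carbon and no aryl group for the ion pair to recognise. The second is a slow closure onto the hindered, twisted ring enone, during which reversal of the first addition would erode the excess at C8. Formation of the C9 epimer through a non-chair closure is a lesser risk.
Fallback: from 7 and 12 the annulation is run without the chiral salt (KOtBu, t-BuOH/THF, rt or warmer). These conditions can be forced, because no excess at C8 has to be protected, and should give racemic diketone F1. LiBH(s-Bu)3 as in step 7 gives racemic alcohol F2. Acylation with (1S)-camphanoyl chloride (pyridine, 4-dimethylaminopyridine) gives the camphanate of the wanted enantiomer F3 and the diastereomeric camphanate of the unwanted enantiomer F4, which are separated by chromatography or crystallisation. KOH/MeOH cleaves F3 and the route is rejoined at 15.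

**Step 8.** The elimination may run toward C7, because the anti hydrogen on C5 is the more shielded one (gem-dimethyl group, axial C9 methyl group). The dichlorophosphate may also be displaced by chloride, or the ring fusion may not be trans, so that no anti hydrogen on C5 is available.
Fallback: from 7 and 12 through 13 as in step 6, the ring is closed with a full equivalent of KN(SiMe3)2 in THF (−78 → 0 °C). The C5=C6 enolate, formed regiospecifically by the conjugate addition, is trapped with N-phenylbis(trifluoromethanesulfonimide) to give enol triflate F5. Transfer hydrogenolysis (Pd(OAc)2, PPh3, HCO2H, Bu3N, DMF, 60 °C) replaces the triflate by hydrogen and gives 16 directly, with the olefin fixed by the way the enolate was made. Steps 7 and 8 are then not needed.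

**Step 10 (with step 11).** The crowded C11 alkoxide may fail to add to CS2. The electron-rich benzylic xanthate may also ionise and rearrange from oxygen to sulfur before the radical step, which would slow or divert the deoxygenation.
Fallback: from 16, dissolving-metal reduction (Li, NH3/THF, −78 °C, then solid NH4Cl) takes the aryl ketone through the benzylic alkoxide of 17 straight to the methylene compound and rejoins the route at 19. This fallback makes no new isolable compound (F0).

**Step 13.** Hydroxide may attack the unhindered methoxy-bearing carbon instead, or hydrolysis may go on to remove both methoxy groups.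
Fallback: from 20, exhaustive hydrolysis (aq NaOH, dioxane, 80 °C; then dilute HCl) gives the dihydroxyquinone F6. Acid-catalysed mono-methylation (MeOH, p-toluenesulfonic acid (cat.), rt) should then etherify only the unhindered hydroxyl, which reacts as a vinylogous acid, and returns to the route at 21.

## Further compounds

F1 | step 6 | racemic 3,4,8,8-tetramethyl-4-(2,3,5,6-tetramethoxybenzoyl)octahydronaphthalen-1(2H)-one with the relative configuration of 14 (one enantiomer drawn) | COc1cc(OC)c(OC)c(C(=O)[C@@]2(C)[C@@H]3CCCC(C)(C)[C@H]3C(=O)C[C@@H]2C)c1OC
F2 | step 6 | racemic C6 axial alcohol with the relative configuration of 15 (one enantiomer drawn) | COc1cc(OC)c(OC)c(C(=O)[C@@]2(C)[C@@H]3CCCC(C)(C)[C@H]3[C@@H](O)C[C@@H]2C)c1OC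
F3 | step 6 | (1S,4R)-4,7,7-trimethyl-3-oxo-2-oxabicyclo[2.2.1]heptane-1-carboxylic (camphanic) ester of alcohol 15 at the C6 oxygen | COc1cc(OC)c(OC)c(C(=O)[C@@]2(C)[C@@H]3CCCC(C)(C)[C@H]3[C@@H](OC(=O)[C@@]45CC[C@@](C)(C(=O)O4)C5(C)C)C[C@@H]2C)c1OC
F4 | step 6 | (1S,4R)-camphanic ester of the enantiomer of alcohol 15 | COc1cc(OC)c(OC)c(C(=O)[C@]2(C)[C@H]3CCCC(C)(C)[C@@H]3[C@H](OC(=O)[C@@]45CC[C@@](C)(C(=O)O4)C5(C)C)C[C@H]2C)c1OC
F5 | step 8 | (3S,4R,4aR)-3,4,8,8-tetramethyl-4-(2,3,5,6-tetramethoxybenzoyl)-2,3,4,4a,5,6,7,8-octahydronaphthalen-1-yl trifluoromethanesulfonate | COc1cc(OC)c(OC)c(C(=O)[C@@]2(C)[C@@H]3CCCC(C)(C)C3=C(OS(=O)(=O)C(F)(F)F)C[C@@H]2C)c1OC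
F0 | step 10 | none | none
F6 | step 13 | 2,5-dihydroxy-3-{[(1R,2S,8aS)-1,2,5,5-tetramethyl-1,2,3,5,6,7,8,8a-octahydronaphthalen-1-yl]methyl}cyclohexa-2,5-diene-1,4-dione | OC1=CC(=O)C(O)=C(C[C@@]2(C)[C@@H]3CCCC(C)(C)C3=CC[C@@H]2C)C1=O
A1 | alternative 1 | (4aS,5R,6S)-1,1,5,6-tetramethyl-5-(2,3,5,6-tetramethoxybenzyl)-3,4,4a,5,6,7-hexahydronaphthalen-2(1H)-one | COc1cc(OC)c(OC)c(C[C@@]2(C)[C@@H]3CCC(=O)C(C)(C)C3=CC[C@@H]2C)c1OC
A2 | alternative 1 | 5,6-dimethyl-5-(2,3,5,6-tetramethoxybenzyl)-4,4a,5,6,7,8-hexahydronaphthalen-2(3H)-one, configured at C8, C9 and C10 as in the target | COc1cc(OC)c(OC)c(C[C@@]2(C)[C@@H]3CCC(=O)C=C3CC[C@@H]2C)c1OC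
A3 | alternative 2 | (1R,2S,8aR)-1,2,5,5-tetramethyl-1,2,3,5,6,7,8,8a-octahydronaphthalene-1-carbaldehyde | O=C[C@@]2(C)[C@@H]3CCCC(C)(C)C3=CC[C@@H]2C
A4 | alternative 2 | 1-ethenyl-6,6-dimethylcyclohex-1-ene | C=CC1=CCCCC1(C)C
A5 | alternative 2 | (E)-2-methylbut-2-enal (tiglic aldehyde) | C/C=C(\C)C=O
A6 | alternative 3 | 8-phenylmenthyl (1R,8aR)-5,5-dimethyl-2-oxo-1-(2,3,5,6-tetramethoxybenzyl)-1,2,3,5,6,7,8,8a-octahydronaphthalene-1-carboxylate (configuration of the auxiliary not encoded in the SMILES of A6 and A7) | COc1cc(OC)c(OC)c(C[C@@]2(C(=O)OC4CC(C)CCC4C(C)(C)c5ccccc5)[C@@H]3CCCC(C)(C)C3=CCC2=O)c1OC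
A7 | alternative 3 | 8-phenylmenthyl 5-(6,6-dimethylcyclohex-1-en-1-yl)-3-oxo-2-(2,3,5,6-tetramethoxybenzyl)pentanoate (C2 epimers) | COc1cc(OC)c(OC)c(CC(C(=O)OC2CC(C)CCC2C(C)(C)c3ccccc3)C(=O)CCC4=CCCCC4(C)C)c1OC
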